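**Retrosynthetic overview**

1. The target is reached by cleaving fifteen aryl methyl ethers. Before that, ring A is freed from a carboxylate on its carbon 6 by ester hydrolysis and loss of CO2.
2. The strategy rests on ring A, numbered so that its carbons 1, 3 and 5 bear the hydroxyls. Carbon 4, between carbons 3 and 5, carries the ether oxygen to carbon 1 of ring B. Ring-A carbons 1, 3 and 5 are read as carbonyl carbons and carbon 4 as the aryloxy-substituted α-carbon of a dimethyl 2-aryloxy-3,5-dioxoheptanedioate. The ring is cut between its carbons 5 and 6 (Claisen cyclisation).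
3. The chain is cut between its ketone carbon 3 and methylene carbon 4 into the half-ester chloride of an aryloxymalonate and neutral 1-methoxy-1,3-bis(trimethylsilyloxy)buta-1,3-diene. The aryloxymalonate comes from the hexamer phenol and dimethyl chloromalonate, so the crowded ether between ring A and ring B is made by SN2 at a malonate carbon.
4. The hexamer phenol BCDEFG is grown from ring G to ring B in five rounds of copper-catalysed etherification with a formyl-activated aryl bromide, each followed by Dakin oxidation of the formyl group to the next phenol.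
5. Rings G, F, E, D, C and B are bought as benzene rings and joined in that order; ring A is the only ring constructed and is formed last.

Key step: step 16

Remark on the chemistry: the two silyl enol ethers of the acetoacetate branch are taken as mixtures of double-bond isomers, because that geometry is lost on acylation. The compounds with the aryloxy-substituted sp3 carbon are racemic; that carbon becomes the aromatic carbon 4 of ring A, so the target has no stereocentre.

**Route**

Step 1
Reactants: 1 3,4,5-trimethoxyphenol; 2 4-bromo-3,5-dimethoxybenzaldehyde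
Product: 3 3,5-dimethoxy-4-(3,4,5-trimethoxyphenoxy)benzaldehyde (dimer aldehyde FG)
Conditions: CuI (10 mol%), picolinic acid (20 mol%), K3PO4, DMSO, 90 °C
Reagents that add atoms: none
Why: Ullmann diaryl ether synthesis in which the unhindered phenoxide of 1 replaces bromide on 2, whose para formyl group activates the carbon–bromine bond between two methoxy groups; 1 has no halogen and 2 no hydroxyl, so only the ether between ring F and ring G can form.

Step 2
Reactants: 3 dimer aldehyde FG
Product: 5 3,5-dimethoxy-4-(3,4,5-trimethoxyphenoxy)phenol (dimer phenol FG), via aryl formate 4 (not isolated)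
Conditions: mCPBA, CH2Cl2, 0 °C to rt; then K2CO3 (cat.), MeOH, rt
Reagents that add atoms: mCPBA (3-chloroperoxybenzoic acid), OOC(=O)c1cccc(Cl)c1
Why: Baeyer–Villiger oxidation in its Dakin form, in which the aryl group, electron-rich through its para aryloxy oxygen, should migrate in preference to hydride to give formate 4, and methanolysis frees the ring-F hydroxyl only after the peracid is spent.

Step 3
Reactants: 5 dimer phenol FG; 6 2-bromo-3,4,5-trimethoxybenzaldehyde
Product: 7 2-[3,5-dimethoxy-4-(3,4,5-trimethoxyphenoxy)phenoxy]-3,4,5-trimethoxybenzaldehyde (trimer aldehyde EFG)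
Conditions: CuI (10 mol%), picolinic acid (20 mol%), K3PO4, DMSO, 90 °C
Reagents that add atoms: none
Why: Ullmann diaryl ether synthesis in which the ortho formyl group of 6 activates the carbon–bromine bond and holds copper next to it, so the unhindered phenoxide of 5 should form the ether between ring E and ring F at the ring-E carbon lying between the formyl and a methoxy group.

Step 4
Reactants: 7 trimer aldehyde EFG
Product: 9 2-[3,5-dimethoxy-4-(3,4,5-trimethoxyphenoxy)phenoxy]-3,4,5-trimethoxyphenol (trimer phenol EFG), via aryl formate 8 (not isolated)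
Conditions: mCPBA, CH2Cl2, 0 °C to rt; then K2CO3 (cat.), MeOH, rt
Reagents that add atoms: mCPBA (3-chloroperoxybenzoic acid), OOC(=O)c1cccc(Cl)c1
Why: Dakin-type Baeyer–Villiger oxidation, made fast by the ortho aryloxy and para methoxy groups on the migrating ring E, followed by formate methanolysis to the ring-E phenol.

Step 5
Reactants: 9 trimer phenol EFG; 2 4-bromo-3,5-dimethoxybenzaldehyde
Product: 10 4-{2-[3,5-dimethoxy-4-(3,4,5-trimethoxyphenoxy)phenoxy]-3,4,5-trimethoxyphenoxy}-3,5-dimethoxybenzaldehyde (tetramer aldehyde DEFG)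
Conditions: CuI (10 mol%), picolinic acid (20 mol%), K3PO4, DMSO, 90 °C
Reagents that add atoms: none
Why: Ullmann diaryl ether synthesis as in step 1, in which the ring-E phenoxide, which keeps one free ortho position, attacks the formyl-activated bromide to set the ether between ring D and ring E.

Step 6
Reactants: 10 tetramer aldehyde DEFG
Product: 12 tetramer phenol DEFG (3,5-dimethoxyphenol carrying at position 4 the aryloxy group of 9), via aryl formate 11 (not isolated)
Conditions: mCPBA, CH2Cl2, 0 °C to rt; then K2CO3 (cat.), MeOH, rt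
Reagents that add atoms: mCPBA (3-chloroperoxybenzoic acid), OOC(=O)c1cccc(Cl)c1
Why: Dakin-type Baeyer–Villiger oxidation as in step 2, the para aryloxy group directing aryl migration, which should give the unhindered ring-D phenol.

Step 7
Reactants: 12 tetramer phenol DEFG; 6 2-bromo-3,4,5-trimethoxybenzaldehyde
Product: 13 pentamer aldehyde CDEFG (3,4,5-trimethoxybenzaldehyde carrying at position 2 the aryloxy group of 12)
Conditions: CuI (10 mol%), picolinic acid (20 mol%), K3PO4, DMSO, 90 °C
Reagents that add atoms: none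
Why: Ullmann diaryl ether synthesis as in step 3, with the ortho formyl group of 6 activating the bromide, to form the ether between ring C and ring D.

Step 8
Reactants: 13 pentamer aldehyde CDEFG
Product: 15 pentamer phenol CDEFG (3,4,5-trimethoxyphenol carrying at position 2 the aryloxy group of 12), via aryl formate 14 (not isolated)
Conditions: mCPBA, CH2Cl2, 0 °C to rt; then K2CO3 (cat.), MeOH, rt
Reagents that add atoms: mCPBA (3-chloroperoxybenzoic acid), OOC(=O)c1cccc(Cl)c1
Why: Dakin-type Baeyer–Villiger oxidation as in step 4, with ortho aryloxy and para methoxy groups on the migrating ring C, to give the ring-C phenol.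

Step 9
Reactants: 15 pentamer phenol CDEFG; 2 4-bromo-3,5-dimethoxybenzaldehyde
Product: 16 hexamer aldehyde BCDEFG (3,5-dimethoxybenzaldehyde carrying at position 4 the aryloxy group of 15)
Conditions: CuI (10 mol%), picolinic acid (20 mol%), K3PO4, DMSO, 90 °C
Reagents that add atoms: none
Why: Ullmann diaryl ether synthesis as in steps 1 and 5, the para formyl group again activating the hindered bromide, to form the ether between ring B and ring C.

Step 10
Reactants: 16 hexamer aldehyde BCDEFG
Product: 18 hexamer phenol BCDEFG (3,5-dimethoxyphenol carrying at position 4 the aryloxy group of 15), via aryl formate 17 (not isolated)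
Conditions: mCPBA, CH2Cl2, 0 °C to rt; then K2CO3 (cat.), MeOH, rt
Reagents that add atoms: mCPBA (3-chloroperoxybenzoic acid), OOC(=O)c1cccc(Cl)c1
Why: Dakin-type Baeyer–Villiger oxidation as in step 2, which should unmask the unhindered ring-B hydroxyl with all fifteen methyl ethers in place.

Step 11
Reactants: 18 hexamer phenol BCDEFG; 19 dimethyl chloromalonate
Product: 20 dimethyl 2-(ArO)propanedioate (ArO = 18 without its hydroxyl hydrogen and bonded through the ring-B oxygen)
Conditions: K2CO3, acetone, reflux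
Reagents that add atoms: none
Why: Williamson-type SN2 alkylation of the unhindered ring-B phenoxide at the doubly ester-activated chlorine-bearing carbon, the usual way to aryloxymalonates; the chloride is chosen over the bromide to avoid halogen transfer to the electron-rich phenoxide.

Step 12
Reactants: 20 dimethyl 2-(ArO)propanedioate
Product: 21 2-(ArO)-3-methoxy-3-oxopropanoic acid (racemic half-ester)
Conditions: KOH (1.0 equiv), MeOH/THF/H2O, 0 °C; then 1 M HCl, 0 °C
Reagents that add atoms: potassium hydroxide, [K+].[OH-]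
Why: Selective monosaponification of a malonate, in which the carboxylate formed first shields the second ester from hydroxide, so one equivalent of base at 0 °C should stop at the half-ester.

Step 13
Reactants: 22 methyl acetoacetate
Product: 23 methyl 3-(trimethylsilyloxy)but-2-enoate (E/Z mixture)
Conditions: Me3SiCl, Et3N, hexane, rt
Reagents that add atoms: chlorotrimethylsilane, C[Si](C)(C)Cl
Why: O-silylation of the enol of a β-keto ester with Me3SiCl and Et3N, a standard silyl enol ether formation.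

Step 14
Reactants: 23 methyl 3-(trimethylsilyloxy)but-2-enoate
Product: 24 1-methoxy-1,3-bis(trimethylsilyloxy)buta-1,3-diene (mixture of isomers at the 1,2-double bond)
Conditions: LiN(i-Pr)2, THF, −78 °C; Me3SiCl, −78 °C to rt
Reagents that add atoms: chlorotrimethylsilane, C[Si](C)(C)Cl
Why: γ-Deprotonation of the vinylogous ester to its dienolate and O-silylation give the 1,3-bis(silyl enol ether), a neutral equivalent of the acetoacetate dianion.

Step 15
Reactants: 21 2-(ArO)-3-methoxy-3-oxopropanoic acid; 24 1-methoxy-1,3-bis(trimethylsilyloxy)buta-1,3-diene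
Product: 26 dimethyl 2-(ArO)-3,5-dioxoheptanedioate (racemic), via acid chloride 25 (not isolated)
Conditions: (COCl)2, DMF (cat.), CH2Cl2, 0 °C to rt, evaporate; then 24 (2 equiv), CH2Cl2, −78 °C to rt; H2O work-up
Reagents that add atoms: none
Why: Acid chloride formation followed by Mukaiyama-type acylation of the 1,3-bis(silyl enol ether) at its terminal carbon, a known route to 3,5-dioxo esters and 3,5-dioxoheptanedioates; the neutral diene leaves the acidic hydrogen of 25 untouched, whereas a lithium or sodium dianion of methyl acetoacetate would simply deprotonate 25.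

Step 16
Reactants: 26 dimethyl 2-(ArO)-3,5-dioxoheptanedioate
Product: 28 methyl 2,4,6-trihydroxy-3-(ArO)benzoate (heptamer with ring A as its carboxylate), via triketone 27 (not isolated)
Conditions: Mg(OMe)2, MeOH, reflux, argon; then 1 M HCl, 0 °C
Reagents that add atoms: none
Why: Mg(OMe)2 should turn 26 into a chelated polyenolate in which the methylene at chain carbon 6, between the chain-end ester and the ketone at chain carbon 5, adds as a carbon nucleophile to the ester carbonyl at chain carbon 1 beside the aryloxy-bearing chain carbon 2; methoxide is expelled to give triketone 27, and its enolisation to the benzene ring (chain carbons 1 to 6 becoming ring-A carbons 5, 4, 3, 2, 1 and 6) takes the product out of every equilibrium. The closest known reaction type is the intramolecular Claisen (Dieckmann-type) condensation by which 3,5-dioxoheptanedioates and 3,5,7-trioxo esters are folded into phloroglucinol carboxylates and acylphloroglucinols. Ring A closes in the 6-exo-trig mode, the attacked carbonyl oxygen lying outside the new six-membered ring, and the only skeletal bond made joins ring-A carbons 6 and 5. No stereocentre is formed, and the racemic centre at chain carbon 2 of 26 ends as the planar carbon 4 of ring A. The selectivity needed is acylation by chain carbon 6 at chain carbon 1 in preference to attack of the aryloxy-bearing chain carbon 2 on the ester at chain carbon 7 and to lactonisation of an enol oxygen to a 2-pyranone; the adduct from chain carbon 2 has a quaternary carbon, cannot aromatise and should be reopened by methoxide, and 2-pyranones are likewise opened by Mg(OMe)2 in methanol, so the one path that ends in an aromatic ring should collect the material. The crowded ether between ring A and ring B is already in place from step 11, and the three ring-A hydroxyls emerge unprotected.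

Step 17
Reactants: 28 methyl 2,4,6-trihydroxy-3-(ArO)benzoate
Product: 30 2-(ArO)benzene-1,3,5-triol (heptamer with ring A free and fifteen methyl ethers), via benzoic acid 29 (not isolated)
Conditions: KOH, H2O/MeOH (degassed), reflux, argon; then HCl to pH 2, 50 °C
Reagents that add atoms: none
Why: Saponification followed by decarboxylation of a 2,4,6-trihydroxybenzoic acid, which loses CO2 readily through protonation at the carboxyl-bearing carbon 6 of ring A as in the classical phloroglucinol synthesis; aryl methyl ethers and diaryl ethers are inert to hot aqueous alkali, and oxygen is excluded to protect ring A.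

Step 18
Reactants: 30 2-(ArO)benzene-1,3,5-triol
Product: 31 target heptamer ABCDEFG (benzene-1,3,5-triol carrying at position 2 the fully demethylated aryloxy group of 18)
Conditions: BBr3 (excess), CH2Cl2, −78 °C to rt, argon; then H2O, 0 °C
Reagents that add atoms: none
Why: Lewis acid cleavage of aryl methyl ethers, in which BBr3 binds each methoxy oxygen and bromide removes the methyl group by SN2; the six diaryl ether bonds offer no sp3 carbon and should survive, and hydrolysis of the aryl borates releases all eighteen hydroxyls.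

**Compound list**

1 | 3,4,5-trimethoxyphenol | COc1cc(O)cc(OC)c1OC | starting material
2 | 4-bromo-3,5-dimethoxybenzaldehyde | COc1cc(C=O)cc(OC)c1Br | starting material
3 | 3,5-dimethoxy-4-(3,4,5-trimethoxyphenoxy)benzaldehyde (dimer aldehyde FG) | O=Cc1cc(OC)c(Oc2cc(OC)c(OC)c(OC)c2)c(OC)c1 | intermediate
4 | 3,5-dimethoxy-4-(3,4,5-trimethoxyphenoxy)phenyl formate | O=COc1cc(OC)c(Oc2cc(OC)c(OC)c(OC)c2)c(OC)c1 | intermediate
5 | 3,5-dimethoxy-4-(3,4,5-trimethoxyphenoxy)phenol (dimer phenol FG) | Oc1cc(OC)c(Oc2cc(OC)c(OC)c(OC)c2)c(OC)c1 | intermediate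
6 | 2-bromo-3,4,5-trimethoxybenzaldehyde | COc1cc(C=O)c(Br)c(OC)c1OC | starting material
7 | 2-[3,5-dimethoxy-4-(3,4,5-trimethoxyphenoxy)phenoxy]-3,4,5-trimethoxybenzaldehyde (trimer aldehyde EFG) | O=Cc1cc(OC)c(OC)c(OC)c1Oc1cc(OC)c(Oc2cc(OC)c(OC)c(OC)c2)c(OC)c1 | intermediate
8 | 2-[3,5-dimethoxy-4-(3,4,5-trimethoxyphenoxy)phenoxy]-3,4,5-trimethoxyphenyl formate | O=COc1cc(OC)c(OC)c(OC)c1Oc1cc(OC)c(Oc2cc(OC)c(OC)c(OC)c2)c(OC)c1 | intermediate
9 | 2-[3,5-dimethoxy-4-(3,4,5-trimethoxyphenoxy)phenoxy]-3,4,5-trimethoxyphenol (trimer phenol EFG) | Oc1cc(OC)c(OC)c(OC)c1Oc1cc(OC)c(Oc2cc(OC)c(OC)c(OC)c2)c(OC)c1 | intermediate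
10 | 4-{2-[3,5-dimethoxy-4-(3,4,5-trimethoxyphenoxy)phenoxy]-3,4,5-trimethoxyphenoxy}-3,5-dimethoxybenzaldehyde (tetramer aldehyde DEFG) | O=Cc1cc(OC)c(Oc2cc(OC)c(OC)c(OC)c2Oc2cc(OC)c(Oc3cc(OC)c(OC)c(OC)c3)c(OC)c2)c(OC)c1 | intermediate
11 | formate ester of tetramer phenol DEFG | O=COc1cc(OC)c(Oc2cc(OC)c(OC)c(OC)c2Oc2cc(OC)c(Oc3cc(OC)c(OC)c(OC)c3)c(OC)c2)c(OC)c1 | intermediate
12 | 4-{2-[3,5-dimethoxy-4-(3,4,5-trimethoxyphenoxy)phenoxy]-3,4,5-trimethoxyphenoxy}-3,5-dimethoxyphenol (tetramer phenol DEFG) | Oc1cc(OC)c(Oc2cc(OC)c(OC)c(OC)c2Oc2cc(OC)c(Oc3cc(OC)c(OC)c(OC)c3)c(OC)c2)c(OC)c1 | intermediate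
13 | pentamer aldehyde CDEFG: 3,4,5-trimethoxybenzaldehyde carrying at position 2 the aryloxy group of 12 | O=Cc1cc(OC)c(OC)c(OC)c1Oc1cc(OC)c(Oc2cc(OC)c(OC)c(OC)c2Oc2cc(OC)c(Oc3cc(OC)c(OC)c(OC)c3)c(OC)c2)c(OC)c1 | intermediate
14 | formate ester of pentamer phenol CDEFG | O=COc1cc(OC)c(OC)c(OC)c1Oc1cc(OC)c(Oc2cc(OC)c(OC)c(OC)c2Oc2cc(OC)c(Oc3cc(OC)c(OC)c(OC)c3)c(OC)c2)c(OC)c1 | intermediate
15 | pentamer phenol CDEFG: 3,4,5-trimethoxyphenol carrying at position 2 the aryloxy group of 12 | Oc1cc(OC)c(OC)c(OC)c1Oc1cc(OC)c(Oc2cc(OC)c(OC)c(OC)c2Oc2cc(OC)c(Oc3cc(OC)c(OC)c(OC)c3)c(OC)c2)c(OC)c1 | intermediate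
16 | hexamer aldehyde BCDEFG: 3,5-dimethoxybenzaldehyde carrying at position 4 the aryloxy group of 15 | O=Cc1cc(OC)c(Oc2cc(OC)c(OC)c(OC)c2Oc2cc(OC)c(Oc3cc(OC)c(OC)c(OC)c3Oc3cc(OC)c(Oc4cc(OC)c(OC)c(OC)c4)c(OC)c3)c(OC)c2)c(OC)c1 | intermediate
17 | formate ester of hexamer phenol BCDEFG | O=COc1cc(OC)c(Oc2cc(OC)c(OC)c(OC)c2Oc2cc(OC)c(Oc3cc(OC)c(OC)c(OC)c3Oc3cc(OC)c(Oc4cc(OC)c(OC)c(OC)c4)c(OC)c3)c(OC)c2)c(OC)c1 | intermediate
18 | hexamer phenol BCDEFG: 3,5-dimethoxyphenol carrying at position 4 the aryloxy group of 15 (its aryloxy group is ArO) | Oc1cc(OC)c(Oc2cc(OC)c(OC)c(OC)c2Oc2cc(OC)c(Oc3cc(OC)c(OC)c(OC)c3Oc3cc(OC)c(Oc4cc(OC)c(OC)c(OC)c4)c(OC)c3)c(OC)c2)c(OC)c1 | intermediate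
19 | dimethyl chloromalonate (dimethyl 2-chloropropanedioate) | COC(=O)C(Cl)C(=O)OC | starting material
20 | dimethyl 2-(ArO)propanedioate | COC(=O)C(Oc1cc(OC)c(Oc2cc(OC)c(OC)c(OC)c2Oc2cc(OC)c(Oc3cc(OC)c(OC)c(OC)c3Oc3cc(OC)c(Oc4cc(OC)c(OC)c(OC)c4)c(OC)c3)c(OC)c2)c(OC)c1)C(=O)OC | intermediate
21 | 2-(ArO)-3-methoxy-3-oxopropanoic acid (racemic) | COC(=O)C(Oc1cc(OC)c(Oc2cc(OC)c(OC)c(OC)c2Oc2cc(OC)c(Oc3cc(OC)c(OC)c(OC)c3Oc3cc(OC)c(Oc4cc(OC)c(OC)c(OC)c4)c(OC)c3)c(OC)c2)c(OC)c1)C(=O)O | intermediate
22 | methyl acetoacetate | COC(=O)CC(C)=O | starting material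
23 | methyl 3-(trimethylsilyloxy)but-2-enoate (E/Z mixture) | COC(=O)C=C(C)O[Si](C)(C)C | intermediate
24 | 1-methoxy-1,3-bis(trimethylsilyloxy)buta-1,3-diene (isomer mixture) | COC(O[Si](C)(C)C)=CC(=C)O[Si](C)(C)C | intermediate
25 | methyl 2-(ArO)-3-chloro-3-oxopropanoate (racemic acid chloride) | COC(=O)C(Oc1cc(OC)c(Oc2cc(OC)c(OC)c(OC)c2Oc2cc(OC)c(Oc3cc(OC)c(OC)c(OC)c3Oc3cc(OC)c(Oc4cc(OC)c(OC)c(OC)c4)c(OC)c3)c(OC)c2)c(OC)c1)C(=O)Cl | intermediate
26 | dimethyl 2-(ArO)-3,5-dioxoheptanedioate (racemic; key-step precursor) | COC(=O)CC(=O)CC(=O)C(Oc1cc(OC)c(Oc2cc(OC)c(OC)c(OC)c2Oc2cc(OC)c(Oc3cc(OC)c(OC)c(OC)c3Oc3cc(OC)c(Oc4cc(OC)c(OC)c(OC)c4)c(OC)c3)c(OC)c2)c(OC)c1)C(=O)OC | intermediate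
27 | methyl 3-(ArO)-2,4,6-trioxocyclohexane-1-carboxylate (triketone tautomer of 28) | COC(=O)C1C(=O)CC(=O)C(Oc2cc(OC)c(Oc3cc(OC)c(OC)c(OC)c3Oc3cc(OC)c(Oc4cc(OC)c(OC)c(OC)c4Oc4cc(OC)c(Oc5cc(OC)c(OC)c(OC)c5)c(OC)c4)c(OC)c3)c(OC)c2)C1=O | intermediate
28 | methyl 2,4,6-trihydroxy-3-(ArO)benzoate (key-step product) | COC(=O)c1c(O)cc(O)c(Oc2cc(OC)c(Oc3cc(OC)c(OC)c(OC)c3Oc3cc(OC)c(Oc4cc(OC)c(OC)c(OC)c4Oc4cc(OC)c(Oc5cc(OC)c(OC)c(OC)c5)c(OC)c4)c(OC)c3)c(OC)c2)c1O | intermediate
29 | 2,4,6-trihydroxy-3-(ArO)benzoic acid | OC(=O)c1c(O)cc(O)c(Oc2cc(OC)c(Oc3cc(OC)c(OC)c(OC)c3Oc3cc(OC)c(Oc4cc(OC)c(OC)c(OC)c4Oc4cc(OC)c(Oc5cc(OC)c(OC)c(OC)c5)c(OC)c4)c(OC)c3)c(OC)c2)c1O | intermediate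
30 | 2-(ArO)benzene-1,3,5-triol (pentadeca-O-methyl heptamer) | Oc1cc(O)c(Oc2cc(OC)c(Oc3cc(OC)c(OC)c(OC)c3Oc3cc(OC)c(Oc4cc(OC)c(OC)c(OC)c4Oc4cc(OC)c(Oc5cc(OC)c(OC)c(OC)c5)c(OC)c4)c(OC)c3)c(OC)c2)c(O)c1 | intermediate
31 | target heptamer ABCDEFG (CNP0292517.0) | Oc1cc(O)c(Oc2cc(O)c(Oc3cc(O)c(O)c(O)c3Oc3cc(O)c(Oc4cc(O)c(O)c(O)c4Oc4cc(O)c(Oc5cc(O)c(O)c(O)c5)c(O)c4)c(O)c3)c(O)c2)c(O)c1 | target

**Step count**

Total: 18 steps. Longest linear sequence: 16 steps (steps 1 to 12, then 15 to 18); steps 13 and 14 form the short diene branch.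

**Three steps most likely to fail**

Step 16 (key step). The polyenolate may acylate the wrong ester, from the aryloxy-bearing carbon or from an enol oxygen onto the chain-end ester, and these closures may not reopen fast enough to feed the aromatising path. The fallback sets out from 21 and comes back at 30; it makes the chain-end ester a tert-butyl ester, which does not accept acyl transfer. tert-Butyl acetoacetate is O-silylated (Me3SiCl, Et3N) to tert-butyl 3-(trimethylsilyloxy)but-2-enoate F1 and then converted (LiN(i-Pr)2, Me3SiCl, THF, −78 °C) into 1-tert-butoxy-1,3-bis(trimethylsilyloxy)buta-1,3-diene F2. Acid chloride 25, made from 21 as in step 15, acylates F2 to give 7-tert-butyl 1-methyl 2-(ArO)-3,5-dioxoheptanedioate F3. With Mg(OMe)2 in methanol F3 can close only onto the methyl ester at the future carbon 5 of ring A and should give tert-butyl 2,4,6-trihydroxy-3-(ArO)benzoate F4. Heating F4 with silica gel in toluene under argon expels 2-methylpropene; the acid 29 then loses CO2 and gives 30, without hot alkali.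

Step 15. Acid chloride 25 may lose HCl to a ketene, or traces of HCl may strip the silyl groups from 24 before acylation at carbon, so that the chain is not formed. The fallback sets out from 18 and comes back at 26 with the roles of the partners inverted. Phenol 18 is O-alkylated with methyl 2-chloro-3-oxobutanoate (K2CO3, acetone) to methyl 2-(ArO)-3-oxobutanoate F5. Me3SiCl and Et3N give methyl 2-(ArO)-3-(trimethylsilyloxy)but-2-enoate F6, and LiN(i-Pr)2 followed by Me3SiCl gives 2-(ArO)-1-methoxy-1,3-bis(trimethylsilyloxy)buta-1,3-diene F7. F7 is acylated at its terminal carbon by methyl 3-chloro-3-oxopropanoate (CH2Cl2, −78 °C to rt), and aqueous work-up gives 26. Here the acid chloride is the simple partner and the aryloxy carbon is part of the nucleophile.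

Step 18. Some of the fifteen methyl ethers may stay uncleaved, and the free octadecaphenol may oxidise in air during isolation. The fallback sets out from 30 and comes back at 31 through a protected form. After BBr3 treatment and a methanol quench, the crude material is acetylated (Ac2O, pyridine) to the octadecaacetate of 31 F8, which is stable and can be chromatographed; under-demethylated fractions are separated and returned to BBr3. F8 is then deacetylated with HCl in methanol under argon, an acid transesterification that avoids phenoxide anions, to give 31.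

**Further compounds**

F1 | step 16 | tert-butyl 3-(trimethylsilyloxy)but-2-enoate (E/Z mixture) | CC(C)(C)OC(=O)C=C(C)O[Si](C)(C)C
F2 | step 16 | 1-tert-butoxy-1,3-bis(trimethylsilyloxy)buta-1,3-diene (isomer mixture) | CC(C)(C)OC(O[Si](C)(C)C)=CC(=C)O[Si](C)(C)C
F3 | step 16 | 7-tert-butyl 1-methyl 2-(ArO)-3,5-dioxoheptanedioate (racemic) | COC(=O)C(Oc1cc(OC)c(Oc2cc(OC)c(OC)c(OC)c2Oc2cc(OC)c(Oc3cc(OC)c(OC)c(OC)c3Oc3cc(OC)c(Oc4cc(OC)c(OC)c(OC)c4)c(OC)c3)c(OC)c2)c(OC)c1)C(=O)CC(=O)CC(=O)OC(C)(C)C
F4 | step 16 | tert-butyl 2,4,6-trihydroxy-3-(ArO)benzoate | CC(C)(C)OC(=O)c1c(O)cc(O)c(Oc2cc(OC)c(Oc3cc(OC)c(OC)c(OC)c3Oc3cc(OC)c(Oc4cc(OC)c(OC)c(OC)c4Oc4cc(OC)c(Oc5cc(OC)c(OC)c(OC)c5)c(OC)c4)c(OC)c3)c(OC)c2)c1O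
F5 | step 15 | methyl 2-(ArO)-3-oxobutanoate (racemic) | COC(=O)C(Oc1cc(OC)c(Oc2cc(OC)c(OC)c(OC)c2Oc2cc(OC)c(Oc3cc(OC)c(OC)c(OC)c3Oc3cc(OC)c(Oc4cc(OC)c(OC)c(OC)c4)c(OC)c3)c(OC)c2)c(OC)c1)C(C)=O
F6 | step 15 | methyl 2-(ArO)-3-(trimethylsilyloxy)but-2-enoate (E/Z mixture) | COC(=O)C(Oc1cc(OC)c(Oc2cc(OC)c(OC)c(OC)c2Oc2cc(OC)c(Oc3cc(OC)c(OC)c(OC)c3Oc3cc(OC)c(Oc4cc(OC)c(OC)c(OC)c4)c(OC)c3)c(OC)c2)c(OC)c1)=C(C)O[Si](C)(C)C
F7 | step 15 | 2-(ArO)-1-methoxy-1,3-bis(trimethylsilyloxy)buta-1,3-diene (isomer mixture) | COC(O[Si](C)(C)C)=C(Oc1cc(OC)c(Oc2cc(OC)c(OC)c(OC)c2Oc2cc(OC)c(Oc3cc(OC)c(OC)c(OC)c3Oc3cc(OC)c(Oc4cc(OC)c(OC)c(OC)c4)c(OC)c3)c(OC)c2)c(OC)c1)C(=C)O[Si](C)(C)C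
F8 | step 18 | octadecaacetate of 31 | CC(=O)Oc1cc(OC(C)=O)c(Oc2cc(OC(C)=O)c(Oc3cc(OC(C)=O)c(OC(C)=O)c(OC(C)=O)c3Oc3cc(OC(C)=O)c(Oc4cc(OC(C)=O)c(OC(C)=O)c(OC(C)=O)c4Oc4cc(OC(C)=O)c(Oc5cc(OC(C)=O)c(OC(C)=O)c(OC(C)=O)c5)c(OC(C)=O)c4)c(OC(C)=O)c3)c(OC(C)=O)c2)c(OC(C)=O)c1
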